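**Plan**
- Retrosynthetic cuts, using naphthoquinone numbering: (i) the acyl–O bond of the isobutyrate. (ii) The quinone bond C1–C2, between the arene-bound carbonyl carbon and the side-chain-bearing carbon, while C1 and C4 are tied together by a bond the target lacks. (iii) The C3–C4 bond, which is then a carbinol–alkyne bond.
- Enabling feature: carbonyl carbons C1 and C4 sit on the adjacent arene carbons C8a and C4a, and C2=C3 is an alkyne at the quinone oxidation level. The quinone ring is therefore an isomer of a 2-alkynyl-2-hydroxybenzocyclobutenone. The 5,8-dioxygenated benzene ring is symmetric, so both carbonyl groups of the parent dione are equivalent.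
- Forward order: the benzene ring is bought. The temporary four-membered ring comes from an aryne [2+2] cycloaddition and is oxidised to the dione, and the methyl ethers are exchanged for silyl ethers. Acetylide addition then makes C3–C4, and thermolysis opens the four-membered ring and closes the quinone ring.
- Stereochemistry: the only stereocentre, C1' (R), is set by asymmetric transfer hydrogenation of an ynone before the coupling and is carried through unchanged.
- End game: global desilylation should give shikonin, and the side-chain hydroxyl is then acylated selectively.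

Key step: step 12

Assumption: 1,1-diethoxyethene, 4-methylpent-3-enoic acid and Ru[(R,R)-TsDPEN](p-cymene) are taken as purchasable, and the target is read as the isobutyrate ester drawn in the SMILES.

**Step 1**
Reactants: 1 2-bromo-1,4-dimethoxybenzene; 2 1,1-diethoxyethene
Product: 5 3,6-dimethoxybenzocyclobuten-1(2H)-one, via 3,6-dimethoxybenzyne 3 (not isolated), via diethyl acetal 4 (not isolated)
Conditions: NaNH2 (excess), 2 (2 equiv), THF, reflux; then 1 M aq HCl, THF, rt
Reagents that add atoms: water, O
Why: Sodium amide removes the proton between Br and OMe and expels bromide, the symmetric aryne 3 is trapped by the electron-rich ketene acetal in the well-known aryne–ketene acetal [2+2] cycloaddition, and dilute acid hydrolyses acetal 4 to the ketone, the symmetry of 3 excluding regioisomers.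

**Step 2**
Reactants: 5 3,6-dimethoxybenzocyclobuten-1(2H)-one
Product: 6 2,2-dibromo-3,6-dimethoxybenzocyclobuten-1(2H)-one
Conditions: NBS (2.2 equiv), (BzO)2 (cat.), PhCF3, reflux
Reagents that add atoms: N-bromosuccinimide, O=C1CCC(=O)N1Br
Why: Wohl–Ziegler radical bromination should occur twice at the only sp3 C–H position, which is both benzylic and alpha to the carbonyl group, as is standard for benzocyclobutenones.

**Step 3**
Reactants: 6 2,2-dibromo-3,6-dimethoxybenzocyclobuten-1(2H)-one
Product: 7 3,6-dimethoxybenzocyclobutene-1,2-dione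
Conditions: 50% aq H2SO4, 60 °C
Reagents that add atoms: water, O
Why: Acid hydrolysis of a geminal dihalide gives the second carbonyl group, and both the aryl methyl ethers and the strained dione tolerate aqueous sulfuric acid.

**Step 4**
Reactants: 7 3,6-dimethoxybenzocyclobutene-1,2-dione
Product: 9 3,6-dihydroxybenzocyclobutene-1,2-dione, via bis(dibromoboryl) ether 8 (not isolated)
Conditions: BBr3 (3 equiv), CH2Cl2, -78 °C to rt; then H2O
Reagents that add atoms: none
Why: Lewis-acid aryl ether cleavage with BBr3, assisted by the neighbouring carbonyl oxygens, removes both methyl groups while nothing acid-sensitive is present, so the phenols can be freed mildly at the end.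

**Step 5**
Reactants: 9 3,6-dihydroxybenzocyclobutene-1,2-dione
Product: 10 3,6-bis(tert-butyldimethylsilyloxy)benzocyclobutene-1,2-dione
Conditions: TBSCl (2.5 equiv), imidazole, DMF, rt
Reagents that add atoms: tert-butyldimethylsilyl chloride, CC(C)(C)[Si](C)(C)Cl
Why: Standard imidazole-promoted silylation of phenols gives ethers that should resist an acetylide at -78 °C and heat, yet fall to fluoride.

**Step 6**
Reactants: 11 4-methylpent-3-enoic acid
Product: 13 N-methoxy-N,4-dimethylpent-3-enamide, via acyl imidazole 12 (not isolated)
Conditions: CDI, CH2Cl2, rt; then MeNH(OMe)·HCl, rt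
Reagents that add atoms: N,O-dimethylhydroxylamine hydrochloride, CNOC.Cl
Why: Amide coupling by way of the acyl imidazole needs no added base, so the beta,gamma-double bond should not move into conjugation.

**Step 7**
Reactants: 13 N-methoxy-N,4-dimethylpent-3-enamide; 14 trimethylsilylacetylene
Product: 17 6-methyl-1-(trimethylsilyl)hept-5-en-1-yn-3-one, via lithium (trimethylsilyl)acetylide 15 (not isolated), via tetrahedral lithium adduct 16 (not isolated)
Conditions: 14, n-BuLi, THF, -78 °C; then 13, -78 to 0 °C; cold sat. aq NH4Cl
Reagents that add atoms: none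
Why: In this Weinreb ketone synthesis the chelated adduct 16 persists until the cold quench, which prevents over-addition and limits contact of the enolisable ynone with base.

**Step 8**
Reactants: 17 6-methyl-1-(trimethylsilyl)hept-5-en-1-yn-3-one
Product: 18 (R)-6-methyl-1-(trimethylsilyl)hept-5-en-1-yn-3-ol
Conditions: Ru[(R,R)-TsDPEN](p-cymene) (1 mol%), i-PrOH, rt, no base
Reagents that add atoms: none
Why: In the Noyori asymmetric transfer hydrogenation of alkynyl ketones the alkynyl pi system takes the place of the aryl group beside the arene ligand, so the (R,R) catalyst should deliver hydride to the face that gives the (R)-propargylic alcohol, while the base-free medium leaves C=C, C≡C and the beta,gamma-alkene position untouched.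

**Step 9**
Reactants: 18 (R)-6-methyl-1-(trimethylsilyl)hept-5-en-1-yn-3-ol
Product: 19 (R)-3-(tert-butyldimethylsilyloxy)-6-methyl-1-(trimethylsilyl)hept-5-en-1-yne
Conditions: TBSCl, imidazole, DMF, rt
Reagents that add atoms: tert-butyldimethylsilyl chloride, CC(C)(C)[Si](C)(C)Cl
Why: Standard O-silylation masks the alcohol against n-BuLi and against thermal redox isomerisation next to the later quinone, and it does not touch the C–O bond of the stereocentre.

**Step 10**
Reactants: 19 (R)-3-(tert-butyldimethylsilyloxy)-6-methyl-1-(trimethylsilyl)hept-5-en-1-yne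
Product: 20 (R)-3-(tert-butyldimethylsilyloxy)-6-methylhept-5-en-1-yne
Conditions: K2CO3 (0.2 equiv), MeOH, rt
Reagents that add atoms: none
Why: Methoxide-catalysed protiodesilylation cleaves only the C(sp)–Si bond, since a secondary TBS ether is stable to K2CO3 in methanol.

**Step 11**
Reactants: 20 (R)-3-(tert-butyldimethylsilyloxy)-6-methylhept-5-en-1-yne; 10 3,6-bis(tert-butyldimethylsilyloxy)benzocyclobutene-1,2-dione
Product: 23 2-[(3R)-3-(tert-butyldimethylsilyloxy)-6-methylhept-5-en-1-ynyl]-3,6-bis(tert-butyldimethylsilyloxy)-2-hydroxybenzocyclobuten-1(2H)-one (both epimers at the carbinol carbon), via lithium acetylide 21 (not isolated), via lithium alkoxide 22 (not isolated)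
Conditions: 20, n-BuLi (1.0 equiv), THF, -78 °C; cannulated into 10, THF, -78 °C; sat. aq NH4Cl at -78 °C
Reagents that add atoms: none
Why: In this 1,2-addition of a lithium acetylide to a benzocyclobutenedione the two carbonyl groups are equivalent by symmetry, so one constitution results, the alkoxide formed shields the remaining ketone from a second addition, and the uncontrolled carbinol centre is erased in step 12.

**Step 12**
Reactants: 23 2-alkynyl-2-hydroxybenzocyclobutenone (both epimers)
Product: 26 5,8-bis(tert-butyldimethylsilyloxy)-2-[(1R)-1-(tert-butyldimethylsilyloxy)-4-methylpent-3-enyl]-1,4-naphthoquinone, via enynylketene 24 (not isolated), via aryl-phenoxyl diradical 25 (not isolated)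
Conditions: degassed p-xylene (0.01 M), 138 °C
Reagents that add atoms: none
Why: Heat opens the four-membered ring of 23 by conrotatory 4π electrocyclic cleavage of the temporary C(=O)–C(OH) bond, and the donor hydroxyl rotates outward, so the alkynyl group turns inward and lies beside the ketene carbon in o-quinoid enynylketene 24. The ketene carbon then bonds to the distal alkyne carbon, the one that bears the side chain, which re-aromatises the benzene ring and gives diradical 25 (phenoxyl at O1, sigma radical at C3), and transfer of the hydroxyl hydrogen to C3 gives quinone 26 at the final oxidation level without any oxidant. The closest known reaction type is the Moore rearrangement of 4-alkynyl-4-hydroxycyclobutenones, which is also known for benzo-fused members that give 1,4-naphthoquinones. The one ring that forms is closed in the 6-endo-dig mode (both alkyne carbons end up in the ring), and the competing 5-exo-dig closure to a 2-alkylideneindane-1,3-dione, which needs a radical-stabilising aryl, silyl or alkoxy group on the alkyne terminus, should be disfavoured by the plain secondary alkyl terminus of 23. No stereocentre is made: the carbinol centre is erased, so both epimers of 23 converge, and C1' is a spectator that should keep its (R) configuration in a neutral, aprotic medium. The position of the side chain next to the new bond follows from the connectivity of 23 alone, and the hydrogen transfer to C3 has to outrun abstraction from the allylic CH2 group, which the free hydroxyl beside the radical centre and high dilution should secure.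

**Step 13**
Reactants: 26 tris-TBS-protected shikonin
Product: 27 shikonin, 5,8-dihydroxy-2-[(1R)-1-hydroxy-4-methylpent-3-enyl]-1,4-naphthoquinone
Conditions: HF·pyridine (excess), pyridine, THF, 0 °C to rt (plastic vessel)
Reagents that add atoms: none
Why: Fluoride-driven desilylation in a buffered, weakly acidic medium should cleave the two activated aryl silyl ethers and the secondary silyl ether at Si–O, avoiding the base-sensitive naphthazarin dianion and leaving the C1'–O bond untouched.

**Step 14**
Reactants: 27 shikonin; 28 isobutyric acid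
Product: 30 isobutylshikonin (shikonin isobutyrate), via O-acylisourea 29 (not isolated)
Conditions: 28 (1.3 equiv), DCC, DMAP (cat.), CH2Cl2, 0 °C to rt, dark
Reagents that add atoms: none
Why: In this Steglich esterification the two peri hydroxyls are locked in strong hydrogen bonds to the quinone carbonyls and are poor nucleophiles, so only the secondary side-chain alcohol should be acylated, with retention because its C–O bond is not broken.

**Compound list**
1 | 2-bromo-1,4-dimethoxybenzene | COc1ccc(OC)c(Br)c1 | starting material
2 | 1,1-diethoxyethene | C=C(OCC)OCC | starting material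
3 | 3,6-dimethoxybenzyne | COC1=CC=C(OC)C#C1 | intermediate
4 | 1,1-diethoxy-3,6-dimethoxybenzocyclobutene | CCOC1(OCC)Cc2c(OC)ccc(OC)c21 | intermediate
5 | 3,6-dimethoxybenzocyclobuten-1(2H)-one (2,5-dimethoxybicyclo[4.2.0]octa-1,3,5-trien-7-one) | O=C1Cc2c(OC)ccc(OC)c21 | intermediate
6 | 2,2-dibromo-3,6-dimethoxybenzocyclobuten-1(2H)-one | O=C1c2c(OC)ccc(OC)c2C1(Br)Br | intermediate
7 | 3,6-dimethoxybenzocyclobutene-1,2-dione | COc1ccc(OC)c2c1C(=O)C2=O | intermediate
8 | 3,6-bis(dibromoboryloxy)benzocyclobutene-1,2-dione | O=C1C(=O)c2c(OB(Br)Br)ccc(OB(Br)Br)c21 | intermediate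
9 | 3,6-dihydroxybenzocyclobutene-1,2-dione | O=C1C(=O)c2c(O)ccc(O)c21 | intermediate
10 | 3,6-bis(tert-butyldimethylsilyloxy)benzocyclobutene-1,2-dione | CC(C)(C)[Si](C)(C)Oc1ccc(O[Si](C)(C)C(C)(C)C)c2c1C(=O)C2=O | intermediate
11 | 4-methylpent-3-enoic acid | CC(C)=CCC(=O)O | starting material
12 | 1-(4-methylpent-3-enoyl)imidazole | CC(C)=CCC(=O)n1ccnc1 | intermediate
13 | N-methoxy-N,4-dimethylpent-3-enamide | CC(C)=CCC(=O)N(C)OC | intermediate
14 | trimethylsilylacetylene | C#C[Si](C)(C)C | starting material
15 | lithium (trimethylsilyl)acetylide | [Li]C#C[Si](C)(C)C | intermediate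
16 | tetrahedral lithium adduct of 13 and 15 | CC(C)=CCC(O[Li])(C#C[Si](C)(C)C)N(C)OC | intermediate
17 | 6-methyl-1-(trimethylsilyl)hept-5-en-1-yn-3-one | CC(C)=CCC(=O)C#C[Si](C)(C)C | intermediate
18 | (R)-6-methyl-1-(trimethylsilyl)hept-5-en-1-yn-3-ol | CC(C)=CC[C@@H](O)C#C[Si](C)(C)C | intermediate
19 | (R)-3-(tert-butyldimethylsilyloxy)-6-methyl-1-(trimethylsilyl)hept-5-en-1-yne | CC(C)=CC[C@@H](O[Si](C)(C)C(C)(C)C)C#C[Si](C)(C)C | intermediate
20 | (R)-3-(tert-butyldimethylsilyloxy)-6-methylhept-5-en-1-yne | CC(C)=CC[C@@H](O[Si](C)(C)C(C)(C)C)C#C | intermediate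
21 | lithium acetylide of 20 | CC(C)=CC[C@@H](O[Si](C)(C)C(C)(C)C)C#C[Li] | intermediate
22 | lithium alkoxide of 23 (both epimers at the carbinol carbon) | CC(C)=CC[C@@H](O[Si](C)(C)C(C)(C)C)C#CC1(O[Li])C(=O)c2c(O[Si](C)(C)C(C)(C)C)ccc(O[Si](C)(C)C(C)(C)C)c21 | intermediate
23 | 2-[(3R)-3-(tert-butyldimethylsilyloxy)-6-methylhept-5-en-1-ynyl]-3,6-bis(tert-butyldimethylsilyloxy)-2-hydroxybenzocyclobuten-1(2H)-one (both epimers at the carbinol carbon) | CC(C)=CC[C@@H](O[Si](C)(C)C(C)(C)C)C#CC1(O)C(=O)c2c(O[Si](C)(C)C(C)(C)C)ccc(O[Si](C)(C)C(C)(C)C)c21 | intermediate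
24 | o-quinoid enynylketene, alkynyl group on the side of the ketene | CC(C)=CC[C@@H](O[Si](C)(C)C(C)(C)C)C#C/C(O)=C1\C(=C=O)C(O[Si](C)(C)C(C)(C)C)=CC=C1O[Si](C)(C)C(C)(C)C | intermediate
25 | diradical: 4-hydroxynaphthalen-1-oxyl with a sigma radical at C3 | CC(C)=CC[C@@H](O[Si](C)(C)C(C)(C)C)c1[c]c(O)c2c(O[Si](C)(C)C(C)(C)C)ccc(O[Si](C)(C)C(C)(C)C)c2c1[O] | intermediate
26 | 5,8-bis(tert-butyldimethylsilyloxy)-2-[(1R)-1-(tert-butyldimethylsilyloxy)-4-methylpent-3-enyl]-1,4-naphthoquinone | CC(C)=CC[C@@H](O[Si](C)(C)C(C)(C)C)C1=CC(=O)c2c(O[Si](C)(C)C(C)(C)C)ccc(O[Si](C)(C)C(C)(C)C)c2C1=O | intermediate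
27 | shikonin, 5,8-dihydroxy-2-[(1R)-1-hydroxy-4-methylpent-3-enyl]-1,4-naphthoquinone | CC(C)=CC[C@@H](O)C1=CC(=O)c2c(O)ccc(O)c2C1=O | intermediate
28 | isobutyric acid | CC(C)C(=O)O | starting material
29 | O-isobutyryl-N,N'-dicyclohexylisourea | CC(C)C(=O)OC(=NC1CCCCC1)NC1CCCCC1 | intermediate
30 | isobutylshikonin, (1R)-1-(5,8-dihydroxy-1,4-dioxo-1,4-dihydronaphthalen-2-yl)-4-methylpent-3-enyl 2-methylpropanoate | CC(C)=CC[C@@H](OC(=O)C(C)C)C1=CC(=O)c2c(O)ccc(O)c2C1=O | target

**Step count**
Total step count: 14. Longest linear sequence: 9 steps (steps 1–5 or steps 6–10, followed by steps 11–14).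

**Steps most likely to fail**

Step 12. Three processes could divert the rearrangement:
- The sigma radical at C3 may abstract an allylic hydrogen of the side chain by 1,5-transfer before the hydroxyl hydrogen arrives.
- The closure may take the five-membered mode.
- The o-quinoid ketene may be lost to oligomerisation.

The fallback replaces the diradical cycloaromatisation by a closed-shell electrocyclisation that forms the same bond. It sets out from 23 and comes back at 26.
- Semihydrogenation of 23 over Lindlar catalyst (H2, quinoline, EtOAc) should give the (Z)-alkenyl carbinol F1.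
- Heating in toluene should open the four-membered ring in the same sense and close the dienylketene by a 6π electrocyclisation. After tautomerisation this gives the protected naphthalene-1,4-diol F2.
- Oxidation with Ag2O in CH2Cl2 should then give 26.

Step 2. Electrophilic bromination of the electron-rich dimethoxyarene ring may compete with the radical chain at the CH2 group, and the second bromination may stall.

The fallback brings in the second oxygen with the two-carbon partner, so no C–H oxidation is needed. It sets out from 1 and comes back at 7, replacing steps 1–3.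
- Aryne 3 is generated from 1 with LiTMP in THF (-78 °C to rt) in the presence of commercial tris(trimethylsiloxy)ethene. The ketene silyl acetal [2+2] cycloaddition should give the tris(trimethylsilyloxy)benzocyclobutene F3.
- Dilute aqueous HCl in THF should free the 2-hydroxy-3,6-dimethoxybenzocyclobutenone F4.
- Dess–Martin oxidation should give 7.

Step 11. Three processes could spoil the addition:
- A silyl group may move from the neighbouring aryl oxygen to the new tertiary alkoxide.
- A second acetylide may add.
- The strained ketol alkoxide may open before the quench.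

The fallback changes the protecting-group strategy to acetals that cannot migrate. It sets out from 9 and comes back at 27.
- Treatment of 9 with MOMCl and i-Pr2NEt in CH2Cl2 should give the bis(methoxymethyl) ether dione F5.
- Addition of lithium acetylide 21 at -78 °C should give the alkynyl carbinol F6.
- Thermolysis in p-xylene should give the bis-MOM silyl-protected quinone F7.
- Aqueous HCl in THF/i-PrOH at rt should remove both acetals and the silyl ether in one operation to give 27.

**Further compounds**
F1 | step 12 | 2-[(1Z,3R)-3-(tert-butyldimethylsilyloxy)-6-methylhepta-1,5-dienyl]-3,6-bis(tert-butyldimethylsilyloxy)-2-hydroxybenzocyclobuten-1(2H)-one | CC(C)=CC[C@@H](O[Si](C)(C)C(C)(C)C)/C=C\C1(O)C(=O)c2c(O[Si](C)(C)C(C)(C)C)ccc(O[Si](C)(C)C(C)(C)C)c21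
F2 | step 12 | 5,8-bis(tert-butyldimethylsilyloxy)-2-[(1R)-1-(tert-butyldimethylsilyloxy)-4-methylpent-3-enyl]naphthalene-1,4-diol | CC(C)=CC[C@@H](O[Si](C)(C)C(C)(C)C)c1cc(O)c2c(O[Si](C)(C)C(C)(C)C)ccc(O[Si](C)(C)C(C)(C)C)c2c1O
F3 | step 2 | 3,6-dimethoxy-1,1,2-tris(trimethylsilyloxy)benzocyclobutene (racemic) | COc1ccc(OC)c2c1C(O[Si](C)(C)C)C2(O[Si](C)(C)C)O[Si](C)(C)C
F4 | step 2 | 2-hydroxy-3,6-dimethoxybenzocyclobuten-1(2H)-one (racemic) | COc1ccc(OC)c2c1C(O)C2=O
F5 | step 11 | 3,6-bis(methoxymethoxy)benzocyclobutene-1,2-dione | O=C1C(=O)c2c(OCOC)ccc(OCOC)c21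
F6 | step 11 | 2-[(3R)-3-(tert-butyldimethylsilyloxy)-6-methylhept-5-en-1-ynyl]-2-hydroxy-3,6-bis(methoxymethoxy)benzocyclobuten-1(2H)-one (both epimers at the carbinol carbon) | CC(C)=CC[C@@H](O[Si](C)(C)C(C)(C)C)C#CC1(O)C(=O)c2c(OCOC)ccc(OCOC)c21
F7 | step 11 | 2-[(1R)-1-(tert-butyldimethylsilyloxy)-4-methylpent-3-enyl]-5,8-bis(methoxymethoxy)-1,4-naphthoquinone | CC(C)=CC[C@@H](O[Si](C)(C)C(C)(C)C)C1=CC(=O)c2c(OCOC)ccc(OCOC)c2C1=O
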